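**Retrosynthetic overview**
1. Target 10 ← phenol 8 by hydroxyl-directed dibromination of ring A at C4 and C6 (last step).
2. Phenol 8 ← methyl ether 6 by O-demethylation.
3. Ether 6 ← phenol 1 + benzyne (from 2) + a positive-bromine donor: a new three-component aryne 1,2-aryloxybromination that forms the diaryl ether C–O bond and the ring B C–Br bond together.
4. No ring is built: ring A comes from 1 and ring B from 2, and they are joined in step 1.

Assumption: the target has no stereocentre and no isolable atropisomerism, so it is achiral and no enantiocontrol is needed.

**Route**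

Step 1
Reactants: 1 2-bromo-6-methoxyphenol; 2 2-(trimethylsilyl)phenyl trifluoromethanesulfonate
Product: 6 1-bromo-2-(2-bromophenoxy)-3-methoxybenzene, via potassium 2-bromo-6-methoxyphenolate 3 (not isolated), via benzyne 4 (not isolated), via [2-(2-bromo-6-methoxyphenoxy)phenyl]potassium 5 (not isolated)
Conditions: KH (1.0 equiv), THF, 0 °C; then BrCl2C–CCl2Br (3 equiv), KF (3.5 equiv), 18-crown-6 (3.5 equiv), 2 (1.6 equiv, syringe pump, 4 h), THF, 0 °C to rt
Reagents that add atoms: 1,2-dibromo-1,1,2,2-tetrachloroethane, BrC(Cl)(Cl)C(Cl)(Cl)Br
Why: Proposed new method: three-component aryne 1,2-aryloxybromination, in which the proton-free phenolate 3 (made with KH so that no conjugate acid remains) adds to benzyne 4 released from 2 by KF/18-crown-6, and the resulting aryl anion 5 is trapped by halophilic attack on a bromine of BrCl2C–CCl2Br, which collapses irreversibly to Cl2C=CCl2 and KBr so that no nucleophilic carbanion by-product competes for benzyne, giving the diaryl ether C–O bond and the ortho C–Br bond of ring B in one operation with no regiochemical issue because benzyne is symmetrical; the closest known reaction types are the fluoride-triggered O-arylation of phenols by arynes (insertion into O–H) and three-component aryne couplings in which a heteroatom nucleophile adds and the aryl anion is quenched by a positive-halogen donor (for example aryne bromothiolation), but the combination of an aryloxide nucleophile with bromine capture has not been demonstrated.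

Step 2
Reactants: 6 1-bromo-2-(2-bromophenoxy)-3-methoxybenzene
Product: 8 3-bromo-2-(2-bromophenoxy)phenol, via dibromo[3-bromo-2-(2-bromophenoxy)phenoxy]borane 7 (not isolated)
Conditions: BBr3 (2.0 equiv), CH2Cl2, –78 °C to rt; then H2O
Reagents that add atoms: none
Why: Lewis-acid ether cleavage: BBr3 coordinates the methoxy oxygen and bromide attacks the methyl carbon (SN2) to give aryloxyborane 7, which hydrolyses on work-up, while the diaryl ether and the aryl bromides are inert.

Step 3
Reactants: 8 3-bromo-2-(2-bromophenoxy)phenol
Product: 10 3,4,6-tribromo-2-(2-bromophenoxy)phenol, via 3,4-dibromo-2-(2-bromophenoxy)phenol 9 (not isolated)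
Conditions: Br2 (2.05 equiv), AcOH, rt
Reagents that add atoms: bromine, BrBr
Why: Electrophilic aromatic bromination: the free hydroxyl directs the two bromines para (C4) and ortho (C6), reinforced by the ortho/para-directing C3 bromine, while ring B (an ortho-bromo aryl ether on an electron-poor oxygen) is far less activated and is untouched at two equivalents.

**Compound list**
1 | 2-bromo-6-methoxyphenol | COc1cccc(Br)c1O | starting material
2 | 2-(trimethylsilyl)phenyl trifluoromethanesulfonate | C[Si](C)(C)c1ccccc1OS(=O)(=O)C(F)(F)F | starting material
3 | potassium 2-bromo-6-methoxyphenolate | COc1cccc(Br)c1[O-].[K+] | intermediate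
4 | benzyne (1,2-didehydrobenzene) | C1=CC=CC#C1 | intermediate
5 | [2-(2-bromo-6-methoxyphenoxy)phenyl]potassium (aryl anion ortho to the ether oxygen on ring B) | COc1cccc(Br)c1Oc1ccccc1[K] | intermediate
6 | 1-bromo-2-(2-bromophenoxy)-3-methoxybenzene | COc1cccc(Br)c1Oc1ccccc1Br | intermediate
7 | dibromo[3-bromo-2-(2-bromophenoxy)phenoxy]borane | BrB(Br)Oc1cccc(Br)c1Oc1ccccc1Br | intermediate
8 | 3-bromo-2-(2-bromophenoxy)phenol | Oc1cccc(Br)c1Oc1ccccc1Br | intermediate
9 | 3,4-dibromo-2-(2-bromophenoxy)phenol | Oc1ccc(Br)c(Br)c1Oc1ccccc1Br | intermediate
10 | 3,4,6-tribromo-2-(2-bromophenoxy)phenol (achiral) | Oc1c(Br)cc(Br)c(Br)c1Oc1ccccc1Br | target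

**Totals**
Total step count: 3. Longest linear sequence: 3.

**Steps most likely to fail**

Step 1 (the proposed new step, highest risk). Three things can go wrong. Anion 5 may pick up a proton and give the ether without the ring B bromine. Phenolate 3 may be C-brominated by the donor. The KBr formed may trap benzyne as 1,2-dibromobenzene. The fallback uses known chemistry, sets out from 1 and comes back at 6. 1-Bromo-2-iodobenzene is oxidised with mCPBA and TsOH·H2O in MeCN to 1-bromo-2-[hydroxy(tosyloxy)iodo]benzene F1. This is condensed in the same pot with 1,3,5-trimethoxybenzene to (2-bromophenyl)(2,4,6-trimethoxyphenyl)iodonium 4-methylbenzenesulfonate F2. Phenol 1 is deprotonated with KOtBu in THF at 0 °C to phenolate 3 and arylated without metal by F2 at 40 °C. The electron-rich trimethoxyphenyl group stays on iodine and the 2-bromophenyl group is transferred to oxygen by ligand coupling, giving 6.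

Step 3. The risk is over-bromination at the position para to oxygen on ring B, or a mixture of under-brominated phenols that is hard to separate. The fallback sets out from 8 and comes back at 10. It replaces the single exhaustive bromination by two reagent-directed, site-specific halogenations with an isolated intermediate. Amine-mediated ortho-bromination (Br2 1.0 equiv, t-BuNH2 2 equiv, toluene, –78 °C), at which the aryl ether ring is inert, gives 3,6-dibromo-2-(2-bromophenoxy)phenol F4. After purification, F4 is brominated at the remaining para position with n-Bu4NBr3 (1.05 equiv) in CH2Cl2/MeOH at rt to give 10.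

Step 2. This is the lowest risk. BBr3 and the HBr formed could cause partial protodebromination or bromine migration on the electron-rich ring, or chelation could leave the cleavage incomplete. The fallback sets out from 6 and comes back at 8. It switches from Lewis-acid cleavage to nucleophilic dealkylation under basic conditions. NaSEt (3 equiv) in DMF at 110 °C attacks the methyl carbon (SN2) and gives sodium 3-bromo-2-(2-bromophenoxy)phenolate F3, which is acidified with 1 M HCl to 8.

Further compounds
F1 | step 1 | 1-bromo-2-[hydroxy(tosyloxy)iodo]benzene | OI(OS(=O)(=O)c1ccc(C)cc1)c1ccccc1Br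
F2 | step 1 | (2-bromophenyl)(2,4,6-trimethoxyphenyl)iodonium 4-methylbenzenesulfonate | COc1cc(OC)c([I+]c2ccccc2Br)c(OC)c1.Cc1ccc(cc1)S(=O)(=O)[O-]
F3 | step 2 | sodium 3-bromo-2-(2-bromophenoxy)phenolate | [Na+].[O-]c1cccc(Br)c1Oc1ccccc1Br
F4 | step 3 | 3,6-dibromo-2-(2-bromophenoxy)phenol | Oc1c(Br)ccc(Br)c1Oc1ccccc1Br
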